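Early on, a flask of starting material, partner and precatalyst makes target slowly. Thursday's read 5% at 4.00 h and 50% at 12.0 h, so time grew by a factor 3.00 and target by 10.0, near the square of the time.

| flask | starting material | partner | precatalyst | temperature | remark | time |
|---|---|---|---|---|---|---|
| Friday's | 0.050 M | 0.10 M | 3.8 mM | 50 °C | run made earlier |  |
| Thursday's | 0.050 M | 0.10 M | 15 mM | 62 °C | run made earlier |  |
| Monday's | 0.050 M | 0.15 M | 7.5 mM | 50 °C | run made earlier |  |
| dusk | 0.050 M | 0.100 M | 7.5 mM | 55 °C |  | 20 h |
| noon | 0.050 M | 0.100 M | 7.5 mM | 70 °C |  | 20 h |
| autumn | 0.050 M | 0.100 M | 7.5 mM |  | at 55 °C until 4.0 h, from then on at 70 °C | 20 h |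

| run | time / h | target / % |
|---|---|---|
| Friday's | 1.50 | 1 |
| Friday's | 4.00 | 4 |
| Friday's | 8.00 | 3 |
| Friday's | 12.0 | 5 |
| Thursday's | 1.50 | 0 |
| Thursday's | 4.00 | 5 |
| Thursday's | 8.00 | 28 |
| Thursday's | 12.0 | 50 |
| Monday's | 1.50 | 1 |
| Monday's | 4.00 | 0 |
| Monday's | 8.00 | 10 |
| Monday's | 12.0 | 16 |

(standard deviation of a reading: 2 percentage points)

- what was read earlier has a scatter of 2 percentage points, one standard deviation

- the flask that comes out highest in amount of target, in percent of the starting material charged, or "all alike" when all lie within 1.5 percentage points (dusk / noon / autumn / all alike)
- target at the end, in percent of the starting material charged, dusk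
- target at the end, in percent of the starting material charged, noon
- target at the end, in percent of the starting material charged, autumn

I read that curve as a rate that itself grows with time, as if something active built up steadily from precatalyst and partner. Starting material is the limiting reagent, with 2.00 equivalents of partner, so I took the end state to be the whole charge as target and asked how fast it is approached.

I turned the settings one at a time. Time enters squared. Precatalyst enters in proportion, so Thursday's flask scales by 0.500. I assumed partner enters squared, so Monday's flask scales by 0.444. From Friday's to Monday's this predicts a factor 4.44, and the readings show 3.20, each carrying a scatter of 2 percentage points. Temperature is what remains between the two scaled flasks, which I spread evenly in the logarithm. Each line below is the time at which the square law, scaled to the charges of dusk, reaches the whole charge.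

At 50 °C: 45.0 h

At 62 °C: 24.0 h

At 55 °C: 34.6 h

At 70 °C: 15.8 h

The third line is the whole-charge time of dusk, the time divided by the square root of the target as a fraction of the charge. Target then goes as the square of the time over the whole-charge time, so 20 h gives dusk 33.4%. Noon's whole-charge time of 15.8 h is sooner than 20 h, so noon must flatten before its end. Autumn spends its first 4.0 h cooler, so I put it below noon.

The forecast reasoned differently: “The delay seems little affected by temperature or loading.” It named noon highest, with dusk 29% (22% to 37%), noon 76% (55% to 93%) and autumn 73% (55% to 90%).

Noon came out highest, as forecast: dusk gave 32.5%, noon 80.5% and autumn 74.0%, each inside its range.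

    starting material + partner + catalyst → target + catalyst, rate k1*[starting material]*[partner]*[catalyst]/(1 + ([starting material]/sat1)) (2.60 mM, k = 2.90 /M²/s, Ea = 51.0 kJ/mol)
    partner + precatalyst → catalyst + spent reagent (k = 1.20 × 10⁻⁴ /M/s, Ea = 64.0 kJ/mol)
    2 partner → homo dimer (k = 6.80 × 10⁻⁵ /M/s, Ea = 80.0 kJ/mol)
    (constants at 70 °C)

Part of why dusk stood at 32.5% at its end is the levelling-off with starting material, together with the hour of the reading: with the levelling-off taken away dusk reached 97.3%, and read ten times later it held 100%. Noon's whole-charge time gives 40.1% at 10.0 h, and noon held 40.4%. For the neighbour of dusk with 0.040 M of partner, the whole-charge time of dusk, with the partner scaled in, gives 5.34%, and that flask gave 6.76%.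

The data are calculated for substances that don't exist; noise was put on by code.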